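## Retrosynthetic overview

1. Target 18 ← desilylation, tertiary acetylation and esterification of cis-diol 11 with (2S,3R)-epoxytiglic acid 14 (from tiglyl alcohol by catalytic asymmetric epoxidation and oxidation).
2. Diol 11 ← α-face dihydroxylation of the ring-A alkene of dienone 10 (anti to the angular methyl).
3. Dienone 10 ← one-pot amine-catalysed asymmetric Mukaiyama–Michael/aldol condensation ([3+3] annulation) of achiral dienal 5 with bis-silyl enol ether 8 (from diacetone alcohol). This step sets the quaternary carbon and closes ring B.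
4. Dienal 5 ← 2,6-dimethylbenzoic acid by Birch reduction, reduction and oxidation/isomerisation.
5. Ring order: ring A comes from the arene, ring B from the annulation, and the oxirane is made separately and attached late.

The annulation catalyst is a cinchona-derived primary amine; whichever of the two pseudo-enantiomers exposes the Si face of C2 of dienal 5 is used.

## Route

Step 1
Reactants: 1 2,6-dimethylbenzoic acid
Product: 2 2,6-dimethylcyclohexa-2,5-diene-1-carboxylic acid
Conditions: Li, NH3(l), THF, −78 °C; NH4Cl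
Reagents that add atoms: none
Why: Birch reduction of a benzoic acid gives the 1,4-dihydro acid by kinetic protonation of the carboxylate-stabilised carbanion at C1, and the product is achiral.

Step 2
Reactants: 2 2,6-dimethylcyclohexa-2,5-diene-1-carboxylic acid
Product: 3 (2,6-dimethylcyclohexa-2,5-dien-1-yl)methanol
Conditions: LiAlH4, THF, 0 °C to rt
Reagents that add atoms: none
Why: Hydride reduction of the acid to the primary alcohol leaves the unconjugated diene untouched.

Step 3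
Reactants: 3 (2,6-dimethylcyclohexa-2,5-dien-1-yl)methanol
Product: 5 2,6-dimethylcyclohexa-1,5-diene-1-carbaldehyde, via 2,6-dimethylcyclohexa-2,5-diene-1-carbaldehyde 4 (not isolated)
Conditions: Dess–Martin periodinane, pyridine, CH2Cl2, 0 °C; then DBU (0.2 equiv), 0 °C to rt, Ar
Reagents that add atoms: none
Why: Dess–Martin oxidation gives the skipped aldehyde, whose doubly allylic α-hydrogen is removed by DBU and returned at the γ-carbon (base-mediated 1,3-prototropic shift) to give the conjugated, achiral dienal.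

Step 4
Reactants: 6 4-hydroxy-4-methylpentan-2-one (diacetone alcohol)
Product: 7 4-methyl-4-(triethylsilyloxy)pentan-2-one
Conditions: TESOTf, 2,6-lutidine, CH2Cl2, −78 °C
Reagents that add atoms: triethylsilyl trifluoromethanesulfonate CC[Si](CC)(CC)OS(=O)(=O)C(F)(F)F
Why: Silyl triflate silylation of the tertiary alcohol blocks retro-aldol cleavage and masks the future C11 hydroxyl so that the later tertiary acetylation is unambiguous.

Step 5
Reactants: 7 4-methyl-4-(triethylsilyloxy)pentan-2-one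
Product: 8 4-methyl-4-(triethylsilyloxy)-2-(trimethylsilyloxy)pent-1-ene
Conditions: LDA, THF, −78 °C; TMSCl
Reagents that add atoms: chlorotrimethylsilane C[Si](C)(C)Cl
Why: Kinetic deprotonation occurs at the unhindered methyl group (not at the neopentyl CH2), and O-silylation fixes the terminal silyl enol ether.

Step 6
Reactants: 5 2,6-dimethylcyclohexa-1,5-diene-1-carbaldehyde; 8 4-methyl-4-(triethylsilyloxy)-2-(trimethylsilyloxy)pent-1-ene
Product: 10 (4aR,8aR)-5,8a-dimethyl-3-[2-(triethylsilyloxy)propan-2-yl]-4a,7,8,8a-tetrahydronaphthalen-2(1H)-one, via keto aldehyde 9 (not isolated)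
Conditions: 9-amino(9-deoxy)epi-quinine or 9-amino(9-deoxy)epi-quinidine (20 mol %, whichever gives the (4aR,8aR)-enone), TFA (40 mol %), H2O (2 equiv), CHCl3, −20 °C to rt; then 40 °C
Reagents that add atoms: none
Why: Proposed new method: a chiral primary amine salt condenses with the fully substituted dienal to an iminium ion (primary amines tolerate the α-branching that blocks secondary amines). The silyl enol ether then adds irreversibly to the Si face of the β-carbon C2 (1,2-attack is blocked by the two flanking substituents), which sets the quaternary centre as 8aR. The resulting dienamine is protonated kinetically at the α-carbon, and the same amine then drives an intramolecular enamine aldol condensation of the ketone CH2 onto the aldehyde, where only the six-membered ring can close. The epimerisable aldehyde α-carbon funnels into the trans-fused enone (both new ring bonds equatorial), which gives 4aR. The closest known reactions are the iminium-catalysed Mukaiyama–Michael addition to enals, primary-amine iminium catalysis of α-branched enals, and amine-catalysed Robinson-type aldol condensation.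

Step 7
Reactants: 10 (4aR,8aR)-5,8a-dimethyl-3-[2-(triethylsilyloxy)propan-2-yl]-4a,7,8,8a-tetrahydronaphthalen-2(1H)-one
Product: 11 (4aR,5S,6R,8aR)-5,6-dihydroxy-5,8a-dimethyl-3-[2-(triethylsilyloxy)propan-2-yl]-4a,5,6,7,8,8a-hexahydronaphthalen-2(1H)-one
Conditions: OsO4 (2 mol %), NMO, acetone/H2O, 0 °C to rt
Reagents that add atoms: N-methylmorpholine N-oxide C[N+]1([O-])CCOCC1; water O
Why: Upjohn syn-dihydroxylation takes the electron-rich trisubstituted alkene in preference to the hindered, electron-poor enone and approaches the face anti to the axial angular methyl, which sets 5S and 6R (cis-diol with the 5-methyl syn to the 8a-methyl).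

Step 8
Reactants: 12 (E)-2-methylbut-2-en-1-ol (tiglyl alcohol)
Product: 13 [(2R,3R)-2,3-dimethyloxiran-2-yl]methanol
Conditions: Ti(OiPr)4 (10 mol %), D-(−)-diethyl tartrate (12 mol %), tBuOOH, 4 Å MS, CH2Cl2, −20 °C
Reagents that add atoms: tert-butyl hydroperoxide CC(C)(C)OO
Why: Sharpless asymmetric epoxidation with D-(−)-tartrate delivers oxygen to the face that gives the (2R,3R)-epoxy alcohol (L-(+)-tartrate gives 2S,3S with E-allylic alcohols of this type), and the E geometry fixes the cis-dimethyl oxirane.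

Step 9
Reactants: 13 [(2R,3R)-2,3-dimethyloxiran-2-yl]methanol
Product: 14 (2S,3R)-2,3-dimethyloxirane-2-carboxylic acid
Conditions: RuCl3 (2 mol %), NaIO4, MeCN/EtOAc/H2O, rt
Reagents that add atoms: sodium periodate [Na+].[O-]I(=O)(=O)=O; water O
Why: RuO4-catalysed oxidation takes the primary alcohol to the glycidic acid without touching the epoxide (the descriptor at C2 changes only because of CIP priorities).

Step 10
Reactants: 11 (4aR,5S,6R,8aR)-5,6-dihydroxy-5,8a-dimethyl-3-[2-(triethylsilyloxy)propan-2-yl]-4a,5,6,7,8,8a-hexahydronaphthalen-2(1H)-one; 14 (2S,3R)-2,3-dimethyloxirane-2-carboxylic acid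
Product: 16 (4aR,5S,6R,8aR)-5-hydroxy-5,8a-dimethyl-2-oxo-3-[2-(triethylsilyloxy)propan-2-yl]-1,2,4a,5,6,7,8,8a-octahydronaphthalen-6-yl (2S,3R)-2,3-dimethyloxirane-2-carboxylate, via mixed anhydride 15 (not isolated)
Conditions: 14, 2,4,6-trichlorobenzoyl chloride, Et3N, THF, rt; then 11, DMAP, toluene, rt to 40 °C
Reagents that add atoms: none
Why: Yamaguchi esterification couples the hindered glycidic acid selectively at the secondary hydroxyl, the tertiary hydroxyl being unreactive under these conditions.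

Step 11
Reactants: 16 (4aR,5S,6R,8aR)-5-hydroxy-5,8a-dimethyl-2-oxo-3-[2-(triethylsilyloxy)propan-2-yl]-1,2,4a,5,6,7,8,8a-octahydronaphthalen-6-yl (2S,3R)-2,3-dimethyloxirane-2-carboxylate
Product: 17 (4aR,5S,6R,8aR)-5-acetoxy-5,8a-dimethyl-2-oxo-3-[2-(triethylsilyloxy)propan-2-yl]-1,2,4a,5,6,7,8,8a-octahydronaphthalen-6-yl (2S,3R)-2,3-dimethyloxirane-2-carboxylate
Conditions: Ac2O (10 equiv), DMAP (2 equiv), Et3N, CH2Cl2, 40 °C
Reagents that add atoms: acetic anhydride CC(=O)OC(C)=O
Why: DMAP-catalysed (Steglich-type) acylation acetylates the only free hydroxyl, the equatorial tertiary one, under base-only conditions that spare the epoxide, the silyl ether and the enone.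

Step 12
Reactants: 17 (4aR,5S,6R,8aR)-5-acetoxy-5,8a-dimethyl-2-oxo-3-[2-(triethylsilyloxy)propan-2-yl]-1,2,4a,5,6,7,8,8a-octahydronaphthalen-6-yl (2S,3R)-2,3-dimethyloxirane-2-carboxylate
Product: 18 (4aR,5S,6R,8aR)-5-acetoxy-3-(2-hydroxypropan-2-yl)-5,8a-dimethyl-2-oxo-1,2,4a,5,6,7,8,8a-octahydronaphthalen-6-yl (2S,3R)-2,3-dimethyloxirane-2-carboxylate (CNP0219255.1)
Conditions: HF·pyridine, pyridine, THF, 0 °C
Reagents that add atoms: none
Why: Buffered fluoride desilylation frees the tertiary allylic alcohol without acyl migration, retro-aldol cleavage or epoxide opening.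

## Compound list

1 | 2,6-dimethylbenzoic acid | Cc1cccc(C)c1C(=O)O | starting material
2 | 2,6-dimethylcyclohexa-2,5-diene-1-carboxylic acid | CC1=CCC=C(C)C1C(=O)O | intermediate
3 | (2,6-dimethylcyclohexa-2,5-dien-1-yl)methanol | CC1=CCC=C(C)C1CO | intermediate
4 | 2,6-dimethylcyclohexa-2,5-diene-1-carbaldehyde | CC1=CCC=C(C)C1C=O | intermediate
5 | 2,6-dimethylcyclohexa-1,5-diene-1-carbaldehyde | CC1=CCCC(C)=C1C=O | intermediate
6 | 4-hydroxy-4-methylpentan-2-one | CC(=O)CC(C)(C)O | starting material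
7 | 4-methyl-4-(triethylsilyloxy)pentan-2-one | CC(=O)CC(C)(C)O[Si](CC)(CC)CC | intermediate
8 | 4-methyl-4-(triethylsilyloxy)-2-(trimethylsilyloxy)pent-1-ene | C=C(O[Si](C)(C)C)CC(C)(C)O[Si](CC)(CC)CC | intermediate
9 | (1R,6R)-2,6-dimethyl-6-[4-methyl-2-oxo-4-(triethylsilyloxy)pentyl]cyclohex-2-ene-1-carbaldehyde | CC1=CCC[C@](C)(CC(=O)CC(C)(C)O[Si](CC)(CC)CC)[C@H]1C=O | intermediate
10 | (4aR,8aR)-5,8a-dimethyl-3-[2-(triethylsilyloxy)propan-2-yl]-4a,7,8,8a-tetrahydronaphthalen-2(1H)-one | CC1=CCC[C@]2(C)CC(=O)C(C(C)(C)O[Si](CC)(CC)CC)=C[C@@H]12 | intermediate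
11 | (4aR,5S,6R,8aR)-5,6-dihydroxy-5,8a-dimethyl-3-[2-(triethylsilyloxy)propan-2-yl]-4a,5,6,7,8,8a-hexahydronaphthalen-2(1H)-one | O[C@@]1(C)[C@@H]2C=C(C(C)(C)O[Si](CC)(CC)CC)C(=O)C[C@@]2(C)CC[C@H]1O | intermediate
12 | (E)-2-methylbut-2-en-1-ol | C/C=C(\C)CO | starting material
13 | [(2R,3R)-2,3-dimethyloxiran-2-yl]methanol | OC[C@@]1(C)O[C@@H]1C | intermediate
14 | (2S,3R)-2,3-dimethyloxirane-2-carboxylic acid | OC(=O)[C@@]1(C)O[C@@H]1C | intermediate
15 | (2S,3R)-2,3-dimethyloxirane-2-carboxylic 2,4,6-trichlorobenzoic anhydride | O=C(OC(=O)[C@@]1(C)O[C@@H]1C)c1c(Cl)cc(Cl)cc1Cl | intermediate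
16 | (4aR,5S,6R,8aR)-5-hydroxy-5,8a-dimethyl-2-oxo-3-[2-(triethylsilyloxy)propan-2-yl]-1,2,4a,5,6,7,8,8a-octahydronaphthalen-6-yl (2S,3R)-2,3-dimethyloxirane-2-carboxylate | O[C@@]1(C)[C@@H]2C=C(C(C)(C)O[Si](CC)(CC)CC)C(=O)C[C@@]2(C)CC[C@H]1OC(=O)[C@@]1(C)O[C@@H]1C | intermediate
17 | (4aR,5S,6R,8aR)-5-acetoxy-5,8a-dimethyl-2-oxo-3-[2-(triethylsilyloxy)propan-2-yl]-1,2,4a,5,6,7,8,8a-octahydronaphthalen-6-yl (2S,3R)-2,3-dimethyloxirane-2-carboxylate | CC(=O)O[C@@]1(C)[C@@H]2C=C(C(C)(C)O[Si](CC)(CC)CC)C(=O)C[C@@]2(C)CC[C@H]1OC(=O)[C@@]1(C)O[C@@H]1C | intermediate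
18 | (4aR,5S,6R,8aR)-5-acetoxy-3-(2-hydroxypropan-2-yl)-5,8a-dimethyl-2-oxo-1,2,4a,5,6,7,8,8a-octahydronaphthalen-6-yl (2S,3R)-2,3-dimethyloxirane-2-carboxylate | CC(=O)O[C@@]1(C)[C@@H]2C=C(C(C)(C)O)C(=O)C[C@@]2(C)CC[C@H]1OC(=O)[C@@]1(C)O[C@@H]1C | target

## Step count and risks

Total steps: 12. Longest linear sequence: 8 (steps 1, 2, 3, 6, 7, 10, 11, 12).

**Step 6 (proposed new annulation).** The risks are:
- a twisted, poorly electrophilic iminium ion and slow quaternary C–C formation;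
- migration of the ring-A double bond into conjugation (towards the 4,6-dienone);
- formation of the cis-fused epimer;
- poor enantiofacial control.

The fallback uses known chemistry, sets out from 5 and returns at 10. Brown allylation of 5 with (−)-Ipc2B(allyl) gives (S)-1-(2,6-dimethylcyclohexa-1,5-dien-1-yl)but-3-en-1-ol F1. Anionic oxy-Cope rearrangement (KH, 18-crown-6, THF) through a chair with equatorial alkoxide transfers the carbinol chirality to the quaternary carbon and gives (1R,6R)-2,6-dimethyl-6-(prop-2-en-1-yl)cyclohex-2-ene-1-carbaldehyde F2. Wacker oxidation (PdCl2, CuCl, O2, DMF/H2O) gives (1R,6R)-2,6-dimethyl-6-(2-oxopropyl)cyclohex-2-ene-1-carbaldehyde F3, and KOH/MeOH aldol condensation gives (4aR,8aR)-5,8a-dimethyl-4a,7,8,8a-tetrahydronaphthalen-2(1H)-one F4. Tandem thia-Michael/aldol with Me2AlSPh then acetone gives 3-(2-hydroxypropan-2-yl)-5,8a-dimethyl-4-(phenylsulfanyl)-3,4,4a,7,8,8a-hexahydronaphthalen-2(1H)-one F5. NaIO4 oxidation and thermal sulfoxide elimination give (4aR,8aR)-3-(2-hydroxypropan-2-yl)-5,8a-dimethyl-4a,7,8,8a-tetrahydronaphthalen-2(1H)-one F6, and TESOTf/2,6-lutidine returns 10.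

**Step 11 (acetylation of a hindered tertiary alcohol next to a bulky ester).** The fallback reverses the order of acylation, sets out from 11 and returns at 17. Selective TMSCl/imidazole silylation of the secondary hydroxyl gives (4aR,5S,6R,8aR)-5-hydroxy-5,8a-dimethyl-3-[2-(triethylsilyloxy)propan-2-yl]-6-(trimethylsilyloxy)-4a,5,6,7,8,8a-hexahydronaphthalen-2(1H)-one F7. With no epoxide present and a smaller neighbour, forcing acetylation (Ac2O, DMAP, Et3N, 60 °C) gives (4aR,5S,6R,8aR)-5,8a-dimethyl-2-oxo-3-[2-(triethylsilyloxy)propan-2-yl]-6-(trimethylsilyloxy)-1,2,4a,5,6,7,8,8a-octahydronaphthalen-5-yl acetate F8. Citric acid in MeOH removes only the TMS group and gives (4aR,5S,6R,8aR)-6-hydroxy-5,8a-dimethyl-2-oxo-3-[2-(triethylsilyloxy)propan-2-yl]-1,2,4a,5,6,7,8,8a-octahydronaphthalen-5-yl acetate F9. Immediate Yamaguchi coupling with 14 (through 15) gives 17; acetyl migration from the tertiary to the secondary oxygen is the point to watch here.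

**Step 3 (air- and base-sensitive dihydrobenzaldehyde: aromatisation or over-isomerisation).** The fallback moves the isomerisation to the ester oxidation level, sets out from 2 and returns at 5. MeI/K2CO3 gives methyl 2,6-dimethylcyclohexa-2,5-diene-1-carboxylate F10. DBU brings the diene into conjugation as methyl 2,6-dimethylcyclohexa-1,5-diene-1-carboxylate F11. DIBAL-H gives (2,6-dimethylcyclohexa-1,5-dien-1-yl)methanol F12, and MnO2 oxidises this allylic alcohol to 5.

## Further compounds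

F1 | step 6 | (S)-1-(2,6-dimethylcyclohexa-1,5-dien-1-yl)but-3-en-1-ol | CC1=CCCC(C)=C1[C@@H](O)CC=C
F2 | step 6 | (1R,6R)-2,6-dimethyl-6-(prop-2-en-1-yl)cyclohex-2-ene-1-carbaldehyde | CC1=CCC[C@](C)(CC=C)[C@H]1C=O
F3 | step 6 | (1R,6R)-2,6-dimethyl-6-(2-oxopropyl)cyclohex-2-ene-1-carbaldehyde | CC1=CCC[C@](C)(CC(C)=O)[C@H]1C=O
F4 | step 6 | (4aR,8aR)-5,8a-dimethyl-4a,7,8,8a-tetrahydronaphthalen-2(1H)-one | CC1=CCC[C@]2(C)CC(=O)C=C[C@@H]12
F5 | step 6 | 3-(2-hydroxypropan-2-yl)-5,8a-dimethyl-4-(phenylsulfanyl)-3,4,4a,7,8,8a-hexahydronaphthalen-2(1H)-one (4aR,8aR; mixture at C3 and C4) | CC1=CCC[C@]2(C)CC(=O)C(C(C)(C)O)C(Sc3ccccc3)[C@@H]12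
F6 | step 6 | (4aR,8aR)-3-(2-hydroxypropan-2-yl)-5,8a-dimethyl-4a,7,8,8a-tetrahydronaphthalen-2(1H)-one | CC1=CCC[C@]2(C)CC(=O)C(C(C)(C)O)=C[C@@H]12
F7 | step 11 | (4aR,5S,6R,8aR)-5-hydroxy-5,8a-dimethyl-3-[2-(triethylsilyloxy)propan-2-yl]-6-(trimethylsilyloxy)-4a,5,6,7,8,8a-hexahydronaphthalen-2(1H)-one | O[C@@]1(C)[C@@H]2C=C(C(C)(C)O[Si](CC)(CC)CC)C(=O)C[C@@]2(C)CC[C@H]1O[Si](C)(C)C
F8 | step 11 | (4aR,5S,6R,8aR)-5,8a-dimethyl-2-oxo-3-[2-(triethylsilyloxy)propan-2-yl]-6-(trimethylsilyloxy)-1,2,4a,5,6,7,8,8a-octahydronaphthalen-5-yl acetate | CC(=O)O[C@@]1(C)[C@@H]2C=C(C(C)(C)O[Si](CC)(CC)CC)C(=O)C[C@@]2(C)CC[C@H]1O[Si](C)(C)C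
F9 | step 11 | (4aR,5S,6R,8aR)-6-hydroxy-5,8a-dimethyl-2-oxo-3-[2-(triethylsilyloxy)propan-2-yl]-1,2,4a,5,6,7,8,8a-octahydronaphthalen-5-yl acetate | CC(=O)O[C@@]1(C)[C@@H]2C=C(C(C)(C)O[Si](CC)(CC)CC)C(=O)C[C@@]2(C)CC[C@H]1O
F10 | step 3 | methyl 2,6-dimethylcyclohexa-2,5-diene-1-carboxylate | COC(=O)C1C(C)=CCC=C1C
F11 | step 3 | methyl 2,6-dimethylcyclohexa-1,5-diene-1-carboxylate | COC(=O)C1=C(C)CCC=C1C
F12 | step 3 | (2,6-dimethylcyclohexa-1,5-dien-1-yl)methanol | OCC1=C(C)CCC=C1C
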